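Losing more substrate than there is partner is impossible: one substrate goes with one partner. The flask on the bench and the two earlier runs stand below.

in all of them: left-handed substrate 0.14 M; right-handed substrate 0.14 M; free catalyst 0.41 mM

| flask | partner | remark | time |
|---|---|---|---|
| summer | 0.084 M | run made earlier |  |
| spring | 0.13 M | run made earlier |  |
| flask | 0.168 M |  | 15 min |

| run | time / min | right-handed substrate / % | left-handed substrate / % |
|---|---|---|---|
| summer | 1.33 | 48.7 | 28.5 |
| summer | 2.50 | 48.9 | 21.3 |
| summer | 5.00 | 47.0 | 22.8 |
| summer | 10.0 | 46.6 | 23.2 |
| summer | 20.0 | 44.0 | 26.3 |
| spring | 4.00 | 47.6 | 8.2 |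
| spring | 8.00 | 44.3 | 9.5 |
| spring | 10.0 | 43.6 | 9.6 |
| spring | 15.0 | 41.0 | 12.0 |
| spring | 20.0 | 37.9 | 12.9 |

(standard deviation of a reading: 1 percentage point)

- whether the excess of right-handed substrate over left-handed substrate among what is left of the two reaches 90% by 15 min (yes / no)
- the highest excess of right-handed substrate over left-handed substrate among what is left of the two up to 15 min

- free catalyst is single-handed; left-handed substrate and right-handed substrate are mirror images of each other, charged as a racemate, each of them at the stated concentration
- the numbers in the tables scatter with a standard deviation of 1 percentage point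

The partner share of this flask, 60.0%, is the partner charged over the two substrates together. Written in concentrations:

f = c(partner) / [c(left-handed substrate) + c(right-handed substrate)]

part of the substrates left at the stop = 1 − f

cap on the excess, while f is below 0.5: f / (1 − f)

In the summer run, f is 30.0%, which makes partner the limiting reagent. The rule gives 70.0% left and a cap of 42.9%. The readings at 2.50 min show 70.2% left and an excess of 39.3%.

The flask on the bench has partner for the whole left-handed charge, with 10 points of the substrates to spare, so the cap falls away. An excess of 90% needs left-handed substrate below 5.26% of the right-handed. The reckoning here says yes, gives no peak value, and expects about 40.0% of the substrates in the flask at the last sampling, mostly right-handed.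

The flask should be sampled by 15 min and not left standing: the summer excess reads 34.7% at 5.00 min and 25.2% at 20.0 min.

The forecast says yes with a top of 91%: “This is borderline, but I lean yes.”

The flask gives yes, reaching 90% at 2.02 min, with a top of 97.9%.

    partner + catalyst intermediate A → free catalyst + left-handed product (k = 50.0 M⁻¹ s⁻¹)
    partner + catalyst intermediate B → free catalyst + right-handed product (k = 0.990 M⁻¹ s⁻¹)
    free catalyst → spent catalyst A (k = 5.80 × 10⁻⁴ s⁻¹)
    partner + free catalyst → spent catalyst B (k = 0.120 M⁻¹ s⁻¹)
    free catalyst + left-handed substrate ⇌ catalyst intermediate A (K = 220 M⁻¹, k = 1100 M⁻¹ s⁻¹)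
    free catalyst + right-handed substrate ⇌ catalyst intermediate B (K = 3.90 M⁻¹, k = 1500 M⁻¹ s⁻¹)
    left-handed substrate ⇌ right-handed substrate (k = 3.10 × 10⁻⁴ s⁻¹)

At 15.0 min the flask holds 41.1% of the two substrates against the 40.0% from 1 − f, with 1.7% of its partner left. The way back from catalyst intermediate B to free catalyst and right-handed substrate is one part of the reason that 58.9% of the two substrates has reacted by then: without that step, the same flask reaches 24.6%. In the spring run, f is 46.4%, so 53.6% should stay, and the readings at 10.0 min show 53.2%.

The earlier runs and the new flask come from a simulation from invented constants, and the scatter is random.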